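## Structural features

The target, 3,4,5-tribromo-2-(2,4-dibromophenoxy)phenol, consists of two benzene rings joined by one ether oxygen. Ring A is a phenol numbered C1 (OH), C2 (ether oxygen), C3, C4 and C5 (three adjacent bromines) and C6 (the only ring hydrogen). Ring B is a 2,4-dibromophenyl group (C1′–O, bromine at C2′ and C4′) bound through oxygen to C2. There is no stereocentre, so no stereochemical relationship has to be set or protected. The fragile groups are the five aryl C–Br bonds, which exclude hydrogenation over palladium, organolithium reagents and dissolving metals, and the free phenol, which is easily oxidised and dominates electrophilic substitution. The real difficulty is regiochemical: the ring A bromines sit at C3 and C5 (meta to the hydroxyl) and at C4, while C6, the carbon the hydroxyl activates most, must stay unsubstituted. A second difficulty is the ether: C2–O–C1′ is flanked by C1–OH, C3–Br and C2′–Br, so a metal-mediated aryl ether coupling would be hindered and would have to choose among several C–Br bonds. The key step exploits the fact that C6–C1(O)–C2(O–ring B) is the skeleton of an aryloxyacetone with the ether already in place, and that C3–C4–C5 is a symmetric three-carbon dialdehyde whose central carbon carries nitrogen. That C4 nitrogen later steers bromine to C3 and C5 and is itself exchanged for the C4 bromine.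

## Logic of the disconnections

13 to 12: only the O–acyl bond at C1 is cut. The phenol must be masked as an electron-poor, hindered ester while ring A is brominated, so that C1–O neither directs bromine to C6 nor is oxidised. The forward step needs an ester cleavage mild enough to leave five C–Br bonds and the diaryl ether untouched.

12 to 10 (through 11): the C4–Br bond is traced back to a C4–N bond. C4 has no directing handle of its own, whereas an amine there can be exchanged for bromide by diazotisation and also does the directing work of the next cut. The forward step must diazotise a weakly basic aniline with two ortho bromines, and bromine transfer must outrun hydrogen abstraction.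

10 to 9: the C3–Br and C5–Br bonds are cut. Both carbons are ortho to the C4 amine, whose para position is blocked by C1–O, so the amine can only send bromine there. This removes two bromines and leaves a simple 1,2,4-trisubstituted ring. The forward step needs exactly two bromine equivalents and must leave C6 and ring B alone.

9 to 8: the amine is traced back to a nitro group, the form in which nitrogen enters with the ring. The forward reduction must not hydrogenolyse C–Br bonds and must not let the ester migrate to nitrogen.

8 to 7: the O–acyl bond is cut to the free nitrophenol. The forward acylation is unproblematic because 7 has a single nucleophilic site.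

7 to 3 and 5: the ring bonds C2–C3 and C5–C6 are cut, which opens ring A into a ketone and a C3 dialdehyde. This is the largest simplification in the plan: the ether bond to ring A never has to be made on an arene, the ring B bromines come from a commercial phenol, and the nitrogen arrives exactly para to the oxygen. The forward step requires both α-carbons of 3 to condense with the two formyl groups of 5 faster than 3 condenses with itself.

3 to 1 and 2: the O–CH2 bond is cut. This is an ordinary phenoxide alkylation and only requires O- rather than C-alkylation.

5 to 4: 5 is traced to 4 by the known exchange of bromide for nitrite with loss of one carbon as CO2. The demand here is one of safety, not selectivity, because solid 5 is impact- and heat-sensitive.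

## Other disconnections considered

Alternative 1: The cut runs through ring B at C1′–C2′ and C5′–C6′, so ring B is assembled around the ether oxygen.
- Forward step: the ethynyl ether A3 of the tribromomethoxyphenol A4 would add as an electron-rich dienophile across C3 and C6 of 3,5-dibromo-2H-pyran-2-one A2. The bridged lactone would lose CO2 to give the methyl ether A1 of the target, and O-demethylation would finish the synthesis.
- In favour: both halves would carry all five bromines before they meet. A4 should come from one electrophilic tribromination, since hydroxyl and methoxyl together activate exactly those three carbons. The electrophilic C6 of A2 matches the nucleophilic terminal carbon of A3, so the oxygen should end up next to C2′–Br. No nitrogen-to-bromine exchange is needed.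
- Against: aryl ethynyl ethers are labile, and their usual preparation goes through a lithium acetylide made with an alkyllithium, which would attack the three C–Br bonds of A4 by halogen–metal exchange. The oxygen of A4 is flanked by bromine and methoxyl, and A3 might not survive the heating that the moderately reactive A2 needs.
- Comparison: the two plans are equal in building one ring from acyclic or non-benzenoid pieces and in avoiding an aryl ether coupling. Alternative 1 would be the better plan on convergence and step count (about six operations against eight) and on avoiding diazonium chemistry. The chosen plan is better on mechanism, because its ring synthesis uses stable reagents in aqueous base and no step brings a carbanion near a C–Br bond.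

Alternative 2: The cut runs through ring B at C3′–C4′ and C5′–C6′.
- Forward step: the 2-aryloxy-3-bromobutadiene A6, made from A4, would undergo a normal-demand Diels–Alder reaction with 1-bromovinyl phenyl sulfone A7 to give the racemic cyclohexene A5. Loss of benzenesulfinic acid and dehydrogenation would then give A1, followed by demethylation.
- In favour: cycloaddition of a 2-oxygenated diene with a strongly activated dienophile is a dependable reaction type. The donor oxygen should place the sulfone carbon para to it, as required. The single stereocentre of A5 is destroyed on aromatisation, so its configuration is irrelevant.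
- Against: A6 is not an easy compound; a hindered phenol must be joined to a bromodiene that can isomerise or polymerise. Aromatisation must remove the sulfinate and two hydrogens while keeping both bromines, and base could just as well eliminate HBr from the carbon that bears both bromine and sulfone, losing the C4′ bromine.
- Comparison: it is the equal of the chosen plan in avoiding an aryl ether coupling and better in needing no diazonium intermediate. It is worse on step count (nine or more operations) and on control, because the oxidation level of ring B must be corrected after the key step, whereas the condensation to 7 gives the aromatic ring directly.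

Alternative 3: No ring bond is cut; all five C–Br bonds are disconnected at once, with an amine at C6 as a removable director.
- Forward step: 2-amino-6-phenoxyphenol A9 would be treated with five equivalents of bromine in acetic acid to give the pentabromide A8. Diazotisation and reductive removal of nitrogen would then give the target.
- In favour: the directing effects are consistent. The C6 amine activates C5 and C3, the hydroxyl activates C4, and the ether oxygen activates C2′ and C4′. The route would be very short.
- Against: a free ortho-aminophenol is readily oxidised by bromine to quinone imines and phenoxazinones. Ring B would have to stop at two bromines while ring A takes three, with C6′ still open. The diazonium ion of an ortho-aminophenol collapses to a quinone diazide, whose reduction is less dependable. A9 itself requires a hindered aryl ether synthesis.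
- Comparison: Alternative 3 would be better on step count and atom economy, and equal in needing one diazonium step. The chosen plan is better on chemoselectivity: the ring B bromines are bought with the starting phenol, only two bromines are placed by direction, and this is done with the phenol masked and on an amine that cannot be oxidised to a quinone.

Key step: step 3

Assumption: 5 is used as freshly filtered, water-wet crystals and is never dried or heated as a solid, because the dry salt is impact- and heat-sensitive.

## Route

Step 1
Reactants: 1 2,4-dibromophenol; 2 chloroacetone
Product: 3 1-(2,4-dibromophenoxy)propan-2-one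
Conditions: K2CO3, KI (cat.), acetone, reflux
Reagents that add atoms: none
Why: Williamson ether synthesis; the phenoxide of 1 (acidified by two bromines, so K2CO3 suffices) displaces chloride from the α-chloro ketone by SN2, helped by the adjacent carbonyl and by in situ chloride–iodide exchange, and O-alkylation is the normal course in a polar aprotic solvent.

Step 2
Reactants: 4 mucobromic acid
Product: 5 sodium nitromalonaldehyde monohydrate
Conditions: NaNO2 (excess), H2O/EtOH, 50–55 °C; then 0 °C, filter, keep water-wet
Reagents that add atoms: NaNO2, [Na+].[O-]N=O; water, O
Why: This is the established nitrite degradation of mucobromic acid: nitrite replaces a vinylic bromide by addition–elimination, the carboxyl carbon leaves as CO2 and the second bromide is hydrolysed, leaving the delocalised nitromalonaldehyde anion, which crystallises as its sodium salt hydrate. For safety the salt is made in small batches behind a shield, the nitrous gases are scrubbed, and the crystals are used wet without drying.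

Step 3
Reactants: 3 1-(2,4-dibromophenoxy)propan-2-one; 5 sodium nitromalonaldehyde monohydrate
Product: 7 2-(2,4-dibromophenoxy)-4-nitrophenol, via acyclic nitro-enal sodium salt 6 (not isolated)
Conditions: NaOH (aq), EtOH/H2O, 0 °C → rt, several days; then HCl (aq)
Reagents that add atoms: none
Why: Hydroxide forms the enolates of 3; the more acidic aryloxymethylene carbon adds to one formyl group of the dialdehyde anion and water is lost (aldol condensation), forming C2–C3 and giving the acyclic salt 6. The methyl-side enolate of 6, whose C1=C6 double bond lies inside the forming ring, then attacks the remaining formyl carbon in a 6-(enolendo)-exo-trig aldol closure that forms C5–C6; a second dehydration and dienone-to-phenol tautomerisation give the 4-nitrophenoxide, which is protonated on acidification. The closest known reaction type is the base-mediated condensation of sodium nitromalonaldehyde with ketones enolisable on both sides to give 4-nitrophenols. No stereocentre is formed, and the C2=C3 geometry of 6 equilibrates through the delocalised anion, so the isomer able to cyclise is always available. The constitution is fixed because the dialdehyde is symmetric: whichever α-carbon reacts first, the ketone carbon becomes C1–OH, the aryloxy carbon becomes C2 and nitrogen sits at C4. The selectivity needed is cross-condensation over self-condensation of 3, which is secured by an excess of 5 and by the irreversible aromatisation that drains the productive pathway. The aryl ether and the C–Br bonds are inert to cold aqueous hydroxide.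

Step 4
Reactants: 7 2-(2,4-dibromophenoxy)-4-nitrophenol
Product: 8 2-(2,4-dibromophenoxy)-4-nitrophenyl 2,2-dimethylpropanoate
Conditions: PivCl, Et3N, DMAP (cat.), CH2Cl2, 0 °C → rt
Reagents that add atoms: pivaloyl chloride, CC(C)(C)C(Cl)=O
Why: DMAP-catalysed O-acylation (nucleophilic acyl substitution) of the acidic nitrophenol; the bulky pivalate is preferred to an acetate because a 4-nitrophenyl acetate is an active ester that would acylate the aniline formed in step 5, and the acyloxy group makes C1–O a weak director that spares C6.

Step 5
Reactants: 8 2-(2,4-dibromophenoxy)-4-nitrophenyl 2,2-dimethylpropanoate
Product: 9 4-amino-2-(2,4-dibromophenoxy)phenyl 2,2-dimethylpropanoate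
Conditions: Fe powder, NH4Cl, EtOH/H2O, 70 °C
Reagents that add atoms: none
Why: Béchamp-type reduction; zerovalent iron transfers electrons to the nitro group stepwise (nitroso, hydroxylamine, amine) in buffered aqueous ethanol, conditions that do not hydrogenolyse aryl C–Br bonds and at whose pH the hindered ester is not solvolysed.

Step 6
Reactants: 9 4-amino-2-(2,4-dibromophenoxy)phenyl 2,2-dimethylpropanoate
Product: 10 4-amino-3,5-dibromo-2-(2,4-dibromophenoxy)phenyl 2,2-dimethylpropanoate
Conditions: NBS (2.05 equiv), MeCN, 0 °C → rt, dark
Reagents that add atoms: N-bromosuccinimide, O=C1CCC(=O)N1Br
Why: Electrophilic aromatic bromination; the C4 amine is by far the strongest donor and its para position is blocked by C1–O, so bromine goes to its ortho carbons C5 (also para to the C2 ether oxygen) and C3 (also ortho to it), whereas C6 is meta to the amine and next to the deactivating acyloxy group and ring B is deactivated by its two bromines.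

Step 7
Reactants: 10 4-amino-3,5-dibromo-2-(2,4-dibromophenoxy)phenyl 2,2-dimethylpropanoate
Product: 12 3,4,5-tribromo-2-(2,4-dibromophenoxy)phenyl 2,2-dimethylpropanoate, via arenediazonium bromide 11 (not isolated)
Conditions: t-BuONO, CuBr2, MeCN, 0 → 60 °C
Reagents that add atoms: CuBr2, [Cu+2].[Br-].[Br-]; tert-butyl nitrite, CC(C)(C)ON=O (its nitrogen appears in 11 and leaves as N2)
Why: Non-aqueous Sandmeyer reaction; the nitrite ester nitrosates the weakly basic 2,6-dibromoaniline to 11, electron transfer from monovalent copper formed in situ gives an aryl radical that takes bromine from CuBr2 with loss of N2, no free ring position remains for copper-mediated bromination, and the diazonium salt is consumed as it forms, which is the safe way to run this step.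

Step 8
Reactants: 12 3,4,5-tribromo-2-(2,4-dibromophenoxy)phenyl 2,2-dimethylpropanoate
Product: 13 3,4,5-tribromo-2-(2,4-dibromophenoxy)phenol
Conditions: LiOH·H2O, THF/H2O, rt; then HCl (aq)
Reagents that add atoms: none
Why: Saponification by acyl–oxygen cleavage; the electron-poor phenoxide is a good leaving group, so even the hindered pivalate should hydrolyse near room temperature, where aryl bromides and the diaryl ether are inert, and acidification returns the free phenol.

## Compound list

1 | 2,4-dibromophenol | Oc1ccc(Br)cc1Br | starting material
2 | chloroacetone | CC(=O)CCl | starting material
3 | 1-(2,4-dibromophenoxy)propan-2-one | CC(=O)COc1ccc(Br)cc1Br | intermediate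
4 | mucobromic acid (3,4-dibromo-5-hydroxyfuran-2(5H)-one) | O=C1OC(O)C(Br)=C1Br | starting material
5 | sodium nitromalonaldehyde monohydrate | [Na+].[O-]C=C(C=O)[N+](=O)[O-].O | intermediate
6 | sodium aci-nitro salt of (3E)-4-(2,4-dibromophenoxy)-2-nitro-5-oxohex-3-enal (drawn for first reaction at the aryloxymethylene carbon; not isolated) | [Na+].CC(=O)/C(Oc1ccc(Br)cc1Br)=C\C(C=O)=[N+]([O-])[O-] | intermediate
7 | 2-(2,4-dibromophenoxy)-4-nitrophenol | Oc1ccc(cc1Oc1ccc(Br)cc1Br)[N+](=O)[O-] | intermediate
8 | 2-(2,4-dibromophenoxy)-4-nitrophenyl 2,2-dimethylpropanoate | CC(C)(C)C(=O)Oc1ccc(cc1Oc1ccc(Br)cc1Br)[N+](=O)[O-] | intermediate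
9 | 4-amino-2-(2,4-dibromophenoxy)phenyl 2,2-dimethylpropanoate | CC(C)(C)C(=O)Oc1ccc(N)cc1Oc1ccc(Br)cc1Br | intermediate
10 | 4-amino-3,5-dibromo-2-(2,4-dibromophenoxy)phenyl 2,2-dimethylpropanoate | CC(C)(C)C(=O)Oc1cc(Br)c(N)c(Br)c1Oc1ccc(Br)cc1Br | intermediate
11 | 2,6-dibromo-3-(2,4-dibromophenoxy)-4-(2,2-dimethylpropanoyloxy)benzenediazonium bromide (not isolated) | CC(C)(C)C(=O)Oc1cc(Br)c([N+]#N)c(Br)c1Oc1ccc(Br)cc1Br.[Br-] | intermediate
12 | 3,4,5-tribromo-2-(2,4-dibromophenoxy)phenyl 2,2-dimethylpropanoate | CC(C)(C)C(=O)Oc1cc(Br)c(Br)c(Br)c1Oc1ccc(Br)cc1Br | intermediate
13 | 3,4,5-tribromo-2-(2,4-dibromophenoxy)phenol | Oc1cc(Br)c(Br)c(Br)c1Oc1ccc(Br)cc1Br | target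

## Step count and risk

Total: 8 steps. Longest linear sequence: 7 steps (steps 1, 3, 4, 5, 6, 7, 8 from 1; the branch through step 2 from 4 is equally long).

Step 3 (key step). The enolate must add to an anionic, weakly electrophilic dialdehyde, so self-condensation of the ketone and hydrolytic deformylation of the dialdehyde salt may outrun ring formation and leave low conversion.
- Fallback, from 1 back to 7: Chan–Lam coupling of 1 with purchased (2-methoxy-5-nitrophenyl)boronic acid [Cu(OAc)2, pyridine, 4 Å molecular sieves, CH2Cl2, air, rt] should give 2,4-dibromo-1-(2-methoxy-5-nitrophenoxy)benzene F1. Copper stays in its divalent and trivalent states here, and these do not insert into aryl C–Br bonds.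
- Cleavage of the methyl ether of F1 with BBr3 (CH2Cl2, −78 → 0 °C) returns to the route at 7. This gives up the ring synthesis and accepts a hindered ether coupling.

Step 2. Exothermic decomposition during the nitrite reaction and loss of material on crystallisation may make the supply of 5 erratic, and the isolation carries the explosion hazard.
- Fallback, from 3 back to 7 without 5: 1-methyl-3,5-dinitropyridin-2(1H)-one F2, made by nitrating commercial 1-methylpyridin-2(1H)-one with HNO3/H2SO4, is a bench-stable equivalent of the dialdehyde.
- With Et3N in warm EtOH, the two α-carbons of 3 should add to C4 and C6 of F2, and the N1–C2–C3 part should leave as N-methyl-2-nitroacetamide. This is a ring transformation of the kind known for this pyridone with ketones and β-keto esters, and it gives 7 directly.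

Step 6. Bromination at the crowded C3 may lag behind, so that excess reagent oxidises the aniline or bromination spills onto C6′ of ring B.
- Fallback, from 9 back to 12: excess CuBr2 in MeCN at rt brominates only the amine-bearing ring through amine-bound divalent copper, each bromination consuming two CuBr2. Adding t-BuONO to the same flask then effects the bromodediazoniation.
- This coupled bromination–deamination passes through 10 and 11 without isolation, makes no new compound, and saves one step.

Step 7. Diazotisation of the hindered, weakly basic amine may be slow, and the aryl radical may abstract hydrogen from the solvent instead of bromine from copper, replacing nitrogen by hydrogen.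
- Fallback, from 10 back to 12: diazotisation with t-BuONO and BF3·OEt2 in THF at −15 °C, trapped at once with pyrrolidine and K2CO3, should give the isolable triazene 3,5-dibromo-2-(2,4-dibromophenoxy)-4-[(E)-(pyrrolidin-1-yl)diazenyl]phenyl 2,2-dimethylpropanoate F3.
- TMSBr in MeCN at 60 °C regenerates the diazonium ion next to bromide and should deliver 12 by an ionic pathway without a hydrogen-abstracting radical.

## Further compounds

F1 | step 3 | 2,4-dibromo-1-(2-methoxy-5-nitrophenoxy)benzene | COc1ccc(cc1Oc1ccc(Br)cc1Br)[N+](=O)[O-]
F2 | step 2 | 1-methyl-3,5-dinitropyridin-2(1H)-one | Cn1cc([N+](=O)[O-])cc([N+](=O)[O-])c1=O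
F0 | step 6 | none | none
F3 | step 7 | 3,5-dibromo-2-(2,4-dibromophenoxy)-4-[(E)-(pyrrolidin-1-yl)diazenyl]phenyl 2,2-dimethylpropanoate | CC(C)(C)C(=O)Oc1cc(Br)c(/N=N/N2CCCC2)c(Br)c1Oc1ccc(Br)cc1Br
A1 | alternative 1 | 1,2,3-tribromo-4-(2,4-dibromophenoxy)-5-methoxybenzene | COc1cc(Br)c(Br)c(Br)c1Oc1ccc(Br)cc1Br
A2 | alternative 1 | 3,5-dibromo-2H-pyran-2-one | O=C1OC=C(Br)C=C1Br
A3 | alternative 1 | 1,2,3-tribromo-4-(ethynyloxy)-5-methoxybenzene | COc1cc(Br)c(Br)c(Br)c1OC#C
A4 | alternative 1 | 2,3,4-tribromo-6-methoxyphenol (4,5,6-tribromoguaiacol) | COc1cc(Br)c(Br)c(Br)c1O
A5 | alternative 2 | racemic 1,2,3-tribromo-4-{[2,4-dibromo-4-(phenylsulfonyl)cyclohex-1-en-1-yl]oxy}-5-methoxybenzene (S enantiomer drawn) | COc1cc(Br)c(Br)c(Br)c1OC1=C(Br)C[C@](Br)(S(=O)(=O)c2ccccc2)CC1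
A6 | alternative 2 | 1,2,3-tribromo-4-[(3-bromobuta-1,3-dien-2-yl)oxy]-5-methoxybenzene | COc1cc(Br)c(Br)c(Br)c1OC(=C)C(Br)=C
A7 | alternative 2 | 1-bromovinyl phenyl sulfone | C=C(Br)S(=O)(=O)c1ccccc1
A8 | alternative 3 | 2-amino-3,4,5-tribromo-6-(2,4-dibromophenoxy)phenol | Nc1c(Br)c(Br)c(Br)c(Oc2ccc(Br)cc2Br)c1O
A9 | alternative 3 | 2-amino-6-phenoxyphenol | Nc1cccc(Oc2ccccc2)c1O
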